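**Plan**

- Ring numbering used below: C1 = C(OH)(CH2OBz) with C7 as its CH2, C2 = CH(OH), C3=C4, C5 = CH(OBz), C6 = CH(OAc).
- Retrosynthesis: put a silyl ether back on O2, shift the C7 benzoate back to O1 and raise C7 to CHO, then cut C1–C2 and C5–C6 together. The enabling feature is the cyclohexene ring: its C3=C4 bond is flanked by two cis O-bearing carbons (C2, C5), the retron of an (E,E)-1,4-dioxygenated butadiene, and C1/C6 carry cis oxygens with a carbonyl-level carbon (C7) on C1, i.e. a (Z)-2,3-diacyloxyacrolein.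
- Forward: diene 5 (2 steps) and dienophile 9 (2 steps) are made separately; the only ring arises in a catalytic asymmetric Diels–Alder reaction; reduction with a 1,2-benzoyl shift and desilylation finish.
- Stereochemistry: C2/C5 cis from the E,E diene, O1/O6 cis from the Z dienophile, C7 cis to O2/O5 from the endo formyl group, absolute configuration from a chiral oxazaborolidinium catalyst; no stereocentre is touched afterwards.
- The five oxygens arrive already differentiated: silyloxy terminus → free 2-OH, enol benzoate → 5-OBz, enol acetate → 6-OAc, the 2-benzoyloxy group of the enal → migrates to O7 and leaves the free 1-OH.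

Key step: step 5

Assumption: (1E,3E)-1,4-diacetoxybutadiene (1) and malonaldehyde tetrabutylammonium salt (6) are taken as purchasable.

**Route**

Step 1
Reactants: 1 (1E,3E)-buta-1,3-diene-1,4-diyl diacetate
Product: 3 (1E,3E)-4-[(triisopropylsilyl)oxy]buta-1,3-dien-1-yl acetate, via potassium 4-acetoxybutadienolate 2 (not isolated)
Conditions: KOt-Bu (1.0 equiv), THF, −78 °C; then i-Pr3SiCl, −78 → 0 °C
Reagents that add atoms: triisopropylsilyl chloride, CC(C)[Si](Cl)(C(C)C)C(C)C
Why: tert-Butoxide should cleave one enol acetate by acyl transfer (enol ester cleavage to a potassium dienolate with retention of the E,E geometry), the resulting anion deactivates the second acetate, and the potassium enolate is silylated at oxygen by the bulky chlorosilane.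

Step 2
Reactants: 3 (1E,3E)-4-[(triisopropylsilyl)oxy]buta-1,3-dien-1-yl acetate
Product: 5 (1E,3E)-4-[(triisopropylsilyl)oxy]buta-1,3-dien-1-yl benzoate, via potassium 4-silyloxybutadienolate 4 (not isolated)
Conditions: KOt-Bu (1.05 equiv), THF, −78 °C; then BzCl, −78 → 0 °C
Reagents that add atoms: benzoyl chloride, O=C(Cl)c1ccccc1
Why: The same enol ester cleavage should remove the remaining acetate (the hindered triisopropylsilyl enol ether is not attacked at −78 °C), and O-acylation of the potassium dienolate by the acid chloride gives the enol benzoate with the E,E geometry intact.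

Step 3
Reactants: 6 tetrabutylammonium (E)-3-oxoprop-1-en-1-olate (malonaldehyde tetrabutylammonium salt)
Product: 7 2-(benzoyloxy)malonaldehyde, as its enol 2-(benzoyloxy)-3-hydroxyprop-2-enal
Conditions: (PhCO2)2 (1.0 equiv), CH2Cl2, 0 °C → rt; then 1 M HCl
Reagents that add atoms: dibenzoyl peroxide, O=C(OOC(=O)c1ccccc1)c1ccccc1
Why: Electrophilic α-benzoyloxylation of a 1,3-dicarbonyl enolate, in which the central carbon attacks the O–O bond of the diacyl peroxide and benzoate leaves, should give the 2-acyloxy dialdehyde, isolated as its stabilised enol after acidification.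

Step 4
Reactants: 7 2-(benzoyloxy)malonaldehyde (enol form)
Product: 9 (Z)-3-acetoxy-2-(benzoyloxy)prop-2-enal, via triethylammonium enolate 8 (not isolated)
Conditions: AcCl (1.05 equiv), Et3N (1.1 equiv), CH2Cl2, −78 → −20 °C
Reagents that add atoms: acetyl chloride, CC(Cl)=O
Why: O-Acylation of a vinylogous acid: the non-chelated ammonium enolate should adopt the W shape (each oxygen anti to the far carbon), so acetylation at oxygen places OAc trans to CHO and cis to OBz, which is the Z enol acetate and also the isomer with the least opposed dipoles.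

Step 5
Reactants: 5 (1E,3E)-4-[(triisopropylsilyl)oxy]buta-1,3-dien-1-yl benzoate; 9 (Z)-3-acetoxy-2-(benzoyloxy)prop-2-enal
Product: 10 (1S,2S,5R,6S)-6-acetoxy-1-formyl-2-[(triisopropylsilyl)oxy]cyclohex-3-ene-1,5-diyl dibenzoate
Conditions: (R)-1-(2-methylphenyl)-3,3-diphenyltetrahydro-1H,3H-pyrrolo[1,2-c][1,3,2]oxazaborole (20 mol %), HNTf2 (17 mol %), CH2Cl2, −78 → −40 °C
Reagents that add atoms: none
Why: The protonated oxazaborolidine binds the formyl oxygen of 9 and lowers its LUMO, and a concerted but asynchronous normal-demand [4+2] cycloaddition should follow, in which the C5–C6 bond (benzoyloxy-bearing diene terminus to the acetoxy-bearing β-carbon) runs ahead of the C1–C2 bond (silyloxy-bearing terminus to the formyl-bearing α-carbon). The closest known reaction type is the chiral oxazaborolidinium-catalysed Diels–Alder reaction of 2-substituted acroleins with 1-oxygenated butadienes. The cyclohexene ring closes by suprafacial–suprafacial addition across the s-cis diene, both ring bonds forming in the one cycloaddition with no separate cyclisation. C2 and C5 come out cis because both oxygens are E (outside) on the diene, O1 and O6 come out cis because the dienophile is Z, the endo position of the catalyst-bound formyl group (Alder rule, as for 2-substituted acroleins with acyclic 1-heteroatom dienes) puts C7 cis to O2 and O5, and the absolute sense comes from the catalyst, whose aryl group should leave the Si face at C2 of the enal open when the sense of induction known for 2-substituted acroleins is transferred. The step needs regioselectivity, secured by the stronger silyloxy donor (largest HOMO coefficient on the benzoyloxy-bearing terminus, matched with the β-carbon of the activated enal), and it needs endo and facial selectivity, secured by single-point formyl binding to the chiral Lewis acid.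

Step 6
Reactants: 10 (1S,2S,5R,6S)-6-acetoxy-1-formyl-2-[(triisopropylsilyl)oxy]cyclohex-3-ene-1,5-diyl dibenzoate
Product: 12 [(1S,2S,5R,6S)-6-acetoxy-5-(benzoyloxy)-1-hydroxy-2-[(triisopropylsilyl)oxy]cyclohex-3-en-1-yl]methyl benzoate, via unrearranged primary alcohol 11 (not isolated)
Conditions: NaBH4, THF/MeOH 4:1, −40 → 0 °C; aq. NH4Cl; crude, DBU (10 mol %), CH2Cl2, 0 °C → rt
Reagents that add atoms: none
Why: Borohydride should reduce only the aldehyde, and the new primary hydroxyl then takes the benzoyl group from the adjacent tertiary oxygen through a five-membered orthoester-type intermediate (1,2-O→O acyl migration, tertiary to primary, with relief of strain), which is expected to outrun the 1,3-shift of the acetate and leaves a product whose only free hydroxyl is tertiary; no stereocentre is touched.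

Step 7
Reactants: 12 [(1S,2S,5R,6S)-6-acetoxy-5-(benzoyloxy)-1-hydroxy-2-[(triisopropylsilyl)oxy]cyclohex-3-en-1-yl]methyl benzoate
Product: 13 [(1R,2S,5R,6S)-6-acetoxy-5-(benzoyloxy)-1,2-dihydroxycyclohex-3-en-1-yl]methyl benzoate
Conditions: HF·pyridine, pyridine/THF, 0 °C → rt
Reagents that add atoms: none
Why: Fluoride-mediated cleavage of the Si–O bond under buffered, weakly acidic conditions should free the allylic hydroxyl without ester loss or acyl migration and without touching any stereocentre (the change of the C1 descriptor from S to R is a priority change only).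

**Compound list**

1 | (1E,3E)-buta-1,3-diene-1,4-diyl diacetate | CC(=O)O/C=C/C=C/OC(C)=O | starting material
2 | potassium (1E,3E)-4-acetoxybuta-1,3-dien-1-olate | CC(=O)O/C=C/C=C/[O-].[K+] | intermediate
3 | (1E,3E)-4-[(triisopropylsilyl)oxy]buta-1,3-dien-1-yl acetate | CC(=O)O/C=C/C=C/O[Si](C(C)C)(C(C)C)C(C)C | intermediate
4 | potassium (1E,3E)-4-[(triisopropylsilyl)oxy]buta-1,3-dien-1-olate | [O-]/C=C/C=C/O[Si](C(C)C)(C(C)C)C(C)C.[K+] | intermediate
5 | (1E,3E)-4-[(triisopropylsilyl)oxy]buta-1,3-dien-1-yl benzoate | O=C(O/C=C/C=C/O[Si](C(C)C)(C(C)C)C(C)C)c1ccccc1 | intermediate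
6 | tetrabutylammonium (E)-3-oxoprop-1-en-1-olate (malonaldehyde tetrabutylammonium salt) | O=C/C=C/[O-].CCCC[N+](CCCC)(CCCC)CCCC | starting material
7 | 2-(benzoyloxy)malonaldehyde, enol form 2-(benzoyloxy)-3-hydroxyprop-2-enal (the enol geometry equilibrates and is not defined) | O=CC(OC(=O)c1ccccc1)=CO | intermediate
8 | triethylammonium (Z)-2-(benzoyloxy)-3-oxoprop-1-en-1-olate | O=CC(/OC(=O)c1ccccc1)=C/[O-].CC[NH+](CC)CC | intermediate
9 | (Z)-3-acetoxy-2-(benzoyloxy)prop-2-enal | CC(=O)O/C=C(\OC(=O)c1ccccc1)C=O | intermediate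
10 | (1S,2S,5R,6S)-6-acetoxy-1-formyl-2-[(triisopropylsilyl)oxy]cyclohex-3-ene-1,5-diyl dibenzoate | CC(=O)O[C@H]1[C@H](OC(=O)c2ccccc2)C=C[C@H](O[Si](C(C)C)(C(C)C)C(C)C)[C@]1(OC(=O)c1ccccc1)C=O | intermediate
11 | (1S,2S,5R,6S)-6-acetoxy-1-(hydroxymethyl)-2-[(triisopropylsilyl)oxy]cyclohex-3-ene-1,5-diyl dibenzoate | CC(=O)O[C@H]1[C@H](OC(=O)c2ccccc2)C=C[C@H](O[Si](C(C)C)(C(C)C)C(C)C)[C@]1(OC(=O)c1ccccc1)CO | intermediate
12 | [(1S,2S,5R,6S)-6-acetoxy-5-(benzoyloxy)-1-hydroxy-2-[(triisopropylsilyl)oxy]cyclohex-3-en-1-yl]methyl benzoate | CC(=O)O[C@H]1[C@H](OC(=O)c2ccccc2)C=C[C@H](O[Si](C(C)C)(C(C)C)C(C)C)[C@]1(O)COC(=O)c1ccccc1 | intermediate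
13 | [(1R,2S,5R,6S)-6-acetoxy-5-(benzoyloxy)-1,2-dihydroxycyclohex-3-en-1-yl]methyl benzoate | CC(=O)O[C@H]1[C@H](OC(=O)c2ccccc2)C=C[C@H](O)[C@]1(O)COC(=O)c1ccccc1 | target

**Count and risks**

Total step count: 7. Longest linear sequence: 5 steps (1 → 3 → 5 → 10 → 12 → 13, or 6 → 7 → 9 → 10 → 12 → 13).

Step 5 (most at risk). The trisubstituted push–pull dienophile may turn over slowly, the silyl dienol ether may add to the activated formyl group in a Mukaiyama-type manner instead of cycloadding, and the facial or endo preference may be weak or reversed. Fallback: enantiocontrol is moved to the end of the route. Setting out from 5 and 9, the cycloaddition is run without catalyst (toluene, 90 °C, or 12 kbar in CH2Cl2) to give the racemate, i.e. 10 together with its mirror image (1R,2R,5S,6R)-6-acetoxy-1-formyl-2-[(triisopropylsilyl)oxy]cyclohex-3-ene-1,5-diyl dibenzoate F1. Steps 6 and 7 applied to the racemate pass, on the mirror-image side, through (1R,2R,5S,6R)-6-acetoxy-1-(hydroxymethyl)-2-[(triisopropylsilyl)oxy]cyclohex-3-ene-1,5-diyl dibenzoate F2 and [(1R,2R,5S,6R)-6-acetoxy-5-(benzoyloxy)-1-hydroxy-2-[(triisopropylsilyl)oxy]cyclohex-3-en-1-yl]methyl benzoate F3, and give 13 mixed with [(1S,2R,5S,6R)-6-acetoxy-5-(benzoyloxy)-1,2-dihydroxycyclohex-3-en-1-yl]methyl benzoate F4. A lipase-catalysed kinetic resolution (Pseudomonas cepacia lipase or Candida antarctica lipase B, vinyl acetate, t-BuOMe) should, by the empirical size rule for secondary alcohols, acetylate the (2R)-alcohol to [(1S,2R,5S,6R)-2,6-diacetoxy-5-(benzoyloxy)-1-hydroxycyclohex-3-en-1-yl]methyl benzoate F5 and leave the (2S)-alcohol, so the route is rejoined at 13.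

Step 6. The acetate on O6 may shift to the new primary hydroxyl in competition with the benzoyl shift from O1, or prolonged base may scramble the two acyl groups. Fallback: the acyl pattern is rebuilt instead of relocated. Setting out from 10, reduction (NaBH4) followed by methanolysis of all three esters (K2CO3, MeOH) gives (1S,2S,3R,6S)-1-(hydroxymethyl)-6-[(triisopropylsilyl)oxy]cyclohex-4-ene-1,2,3-triol F6. Benzoylation of the two most accessible hydroxyls, the primary one and the allylic one (BzCl 2.1 equiv, pyridine, CH2Cl2, −30 °C), gives [(1S,2S,5R,6S)-5-(benzoyloxy)-1,6-dihydroxy-2-[(triisopropylsilyl)oxy]cyclohex-3-en-1-yl]methyl benzoate F7. Acetylation of the remaining secondary hydroxyl (Ac2O, pyridine, DMAP cat., 0 °C; the tertiary hydroxyl stays free) rejoins the route at 12.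

Step 3. The weakly nucleophilic malonaldehyde enolate may react slowly with the peroxide, proton transfer from the more acidic product may stall the conversion, and a second benzoyloxylation may occur. Fallback: the oxygen is brought in by rearrangement instead of by enolate oxidation. Setting out from 6, O-benzoylation (BzCl, CH2Cl2, 0 °C) gives (E)-3-oxoprop-1-en-1-yl benzoate F8. Epoxidation with dimethyldioxirane (acetone, 0 °C) gives the enol ester epoxide trans-3-formyloxiran-2-yl benzoate F9 (racemic). Warming (toluene, 60 °C) should trigger the 1,2-acyloxy shift typical of enol ester epoxides and deliver 7, where the route is rejoined.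

**Further compounds**

F1 | step 5 | (1R,2R,5S,6R)-6-acetoxy-1-formyl-2-[(triisopropylsilyl)oxy]cyclohex-3-ene-1,5-diyl dibenzoate | CC(=O)O[C@@H]1[C@@H](OC(=O)c2ccccc2)C=C[C@@H](O[Si](C(C)C)(C(C)C)C(C)C)[C@@]1(OC(=O)c1ccccc1)C=O
F2 | step 5 | (1R,2R,5S,6R)-6-acetoxy-1-(hydroxymethyl)-2-[(triisopropylsilyl)oxy]cyclohex-3-ene-1,5-diyl dibenzoate | CC(=O)O[C@@H]1[C@@H](OC(=O)c2ccccc2)C=C[C@@H](O[Si](C(C)C)(C(C)C)C(C)C)[C@@]1(OC(=O)c1ccccc1)CO
F3 | step 5 | [(1R,2R,5S,6R)-6-acetoxy-5-(benzoyloxy)-1-hydroxy-2-[(triisopropylsilyl)oxy]cyclohex-3-en-1-yl]methyl benzoate | CC(=O)O[C@@H]1[C@@H](OC(=O)c2ccccc2)C=C[C@@H](O[Si](C(C)C)(C(C)C)C(C)C)[C@@]1(O)COC(=O)c1ccccc1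
F4 | step 5 | [(1S,2R,5S,6R)-6-acetoxy-5-(benzoyloxy)-1,2-dihydroxycyclohex-3-en-1-yl]methyl benzoate | CC(=O)O[C@@H]1[C@@H](OC(=O)c2ccccc2)C=C[C@@H](O)[C@@]1(O)COC(=O)c1ccccc1
F5 | step 5 | [(1S,2R,5S,6R)-2,6-diacetoxy-5-(benzoyloxy)-1-hydroxycyclohex-3-en-1-yl]methyl benzoate | CC(=O)O[C@@H]1[C@@H](OC(=O)c2ccccc2)C=C[C@@H](OC(C)=O)[C@@]1(O)COC(=O)c1ccccc1
F6 | step 6 | (1S,2S,3R,6S)-1-(hydroxymethyl)-6-[(triisopropylsilyl)oxy]cyclohex-4-ene-1,2,3-triol | O[C@H]1[C@H](O)C=C[C@H](O[Si](C(C)C)(C(C)C)C(C)C)[C@]1(O)CO
F7 | step 6 | [(1S,2S,5R,6S)-5-(benzoyloxy)-1,6-dihydroxy-2-[(triisopropylsilyl)oxy]cyclohex-3-en-1-yl]methyl benzoate | O[C@H]1[C@H](OC(=O)c2ccccc2)C=C[C@H](O[Si](C(C)C)(C(C)C)C(C)C)[C@]1(O)COC(=O)c1ccccc1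
F8 | step 3 | (E)-3-oxoprop-1-en-1-yl benzoate | O=C/C=C/OC(=O)c1ccccc1
F9 | step 3 | trans-3-formyloxiran-2-yl benzoate (racemic, one enantiomer drawn) | O=C[C@H]1O[C@@H]1OC(=O)c1ccccc1
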